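**Retrosynthetic overview**

- Feature: ring A (the 2,4-disubstituted oxazole) carries C2–N3–C4–C5 in the connectivity C≡N–CH2–CO2Me of an isocyanoacetate, and chain C2–C6 with O3, O4 and O5 is 2,6-dideoxy-L-lyxo-hexose, so chain C1 is the sugar aldehyde carbon.
- Disconnections: C2(ring A)–CH2 by Negishi coupling of C2-zincated ring A with 5-(chloromethyl)oxazole (ring B bought intact); ring A O1–C5 by cyclodehydration of an N-formyl α-amino aldehyde; C1–C4(ring A) by a gold-catalysed asymmetric isocyanoacetate aldol on the open-chain deoxyfucose aldehyde.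
- Ring order: temporary trans-4,5-dihydrooxazole (step 8), opened by hydrolysis, then ring A (step 13); ring B is never built.
- Aldehyde from 3,4-di-O-acetyl-L-fucal: O3 is silylated and O4 myristoylated on the glycal, and the ring is opened as a dithiane so that O5 can be silylated without acyl migration.

Key step: step 8

Remark: chain atoms are numbered C1 (carbinol on ring A C4) to C6 (methyl) and TBS is tert-butyldimethylsilyl; the (R)-(S) ligand series is assumed to direct aldehyde 9 as it does simple aliphatic aldehydes, to the (4S,5R)-oxazoline.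

**Route**

Step 1
Reactants: 1 3,4-di-O-acetyl-L-fucal
Product: 2 L-fucal
Conditions: NaOMe (0.1 equiv), MeOH, 25 °C
Reagents that add atoms: none
Why: Zemplén transesterification removes both acetates with catalytic methoxide and leaves the enol ether and all stereocentres untouched.

Step 2
Reactants: 2 L-fucal
Product: 3 3-O-TBS-L-fucal
Conditions: TBSCl (1.05 equiv), imidazole, DMF, 0 °C
Reagents that add atoms: tert-butyldimethylsilyl chloride, CC(C)(C)[Si](C)(C)Cl
Why: Regioselective silyl ether formation, since the equatorial allylic 3-OH is more accessible than the axial 4-OH next to the C5 methyl group, so one equivalent of silyl chloride should mark O3 only.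

Step 3
Reactants: 3 3-O-TBS-L-fucal; 4 myristic acid
Product: 5 3-O-TBS-4-O-tetradecanoyl-L-fucal
Conditions: DCC, DMAP (0.2 equiv), CH2Cl2, 0 → 25 °C
Reagents that add atoms: none
Why: Steglich esterification acylates the one remaining (axial) hydroxyl, so the myristate sits on chain O4 while the pyran ring still masks O5.

Step 4
Reactants: 5 3-O-TBS-4-O-tetradecanoyl-L-fucal
Product: 6 3-O-TBS-4-O-tetradecanoyl-2,6-dideoxy-L-lyxo-hexopyranose (anomer mixture)
Conditions: PPh3·HBr (5 mol%), H2O (5 equiv), THF, 25 °C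
Reagents that add atoms: water, O
Why: Acid-catalysed Markovnikov hydration of the glycal enol ether through the oxocarbenium ion, under a mild phosphonium bromide catalyst that should avoid Ferrier rearrangement and spare the silyl ether and ester.

Step 5
Reactants: 6 3-O-TBS-4-O-tetradecanoyl-2,6-dideoxy-L-lyxo-hexopyranose
Product: 7 open-chain 1,3-dithiane with free O5–H
Conditions: HS(CH2)3SH (1.5 equiv), BF3·OEt2 (0.5 equiv), CH2Cl2, −40 °C
Reagents that add atoms: propane-1,3-dithiol, SCCCS
Why: Lewis-acid dithioacetalisation of a 2-deoxy lactol, in which the second thiol opens the ring to the dithiane and frees O5 under non-basic conditions, so the neighbouring O4 myristate should not migrate as it could in a borohydride ring opening.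

Step 6
Reactants: 7 open-chain 1,3-dithiane with free O5–H
Product: 8 3,5-bis-O-TBS dithiane
Conditions: TBSOTf, 2,6-lutidine, CH2Cl2, −78 °C
Reagents that add atoms: tert-butyldimethylsilyl triflate, CC(C)(C)[Si](C)(C)OS(=O)(=O)C(F)(F)F
Why: Silyl ether formation with a silyl triflate and a hindered weak base is fast at low temperature, which caps O5 before any acyl shift can occur.

Step 7
Reactants: 8 3,5-bis-O-TBS dithiane
Product: 9 (3S,4R,5S)-3,5-bis(TBS-oxy)-4-(tetradecanoyloxy)hexanal
Conditions: PhI(OCOCF3)2 (1.5 equiv), NaHCO3, MeCN/H2O 9:1, 0 °C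
Reagents that add atoms: water, O
Why: Oxidative dithiane hydrolysis (sulfur activation by the hypervalent iodine reagent, then hydrolysis of the thionium ion) is a buffered, fast unmasking that silyl ethers, the ester and the β-silyloxy aldehyde should tolerate.

Step 8
Reactants: 9 (3S,4R,5S)-3,5-bis(TBS-oxy)-4-(tetradecanoyloxy)hexanal; 10 methyl isocyanoacetate
Product: 11 methyl (4S,5R)-trans-5-(protected acylated chain)-4,5-dihydrooxazole-4-carboxylate
Conditions: [Au(CNC6H11)2]BF4 (1 mol%), (R)-N-methyl-N-[2-(morpholin-4-yl)ethyl]-1-[(S)-1',2-bis(diphenylphosphino)ferrocenyl]ethylamine (1.1 mol%), CH2Cl2, 25 °C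
Reagents that add atoms: none
Why: The isocyanide of 10 binds to the cationic monovalent gold centre held by the two phosphines, the pendant morpholine removes an α-proton, and the ammonium-paired enolate adds to the aldehyde carbon of 9 to form the C1–C4(ring A) bond. The alkoxide then attacks the gold-bound isocyanide carbon in a 5-endo-dig closure to give the 4,5-dihydrooxazole, and protodeauration frees the catalyst. The closest known reaction is the Ito–Hayashi asymmetric aldol of isocyanoacetates with aliphatic aldehydes, which delivers trans-5-alkyl-oxazoline-4-carboxylates. Oxazoline C5 (chain C1) is set by the ligand, which presents the ion-paired enolate to one aldehyde face, and C4 follows as the trans partner through the preferred open transition state. The step needs the 5R configuration (1,3-syn to O3); because 9 has a CH2 group next to the carbonyl, the bias from the C3 silyloxy centre should be weak and the (R)-(S) ligand should decide, with the mirror-image ligand available if the pairing proves mismatched. Only C5 has to be right, since C4 becomes sp2 in ring A, and C5 epimers are diastereomers that chromatography can remove.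

Step 9
Reactants: 11 methyl (4S,5R)-trans-oxazoline-4-carboxylate
Product: 13 N-formyl β-hydroxy amino ester, via formate ester ammonium chloride 12 (not isolated)
Conditions: 0.5 M aq. HCl (1.1 equiv), THF, 0 °C; then aq. NaHCO3, 25 °C
Reagents that add atoms: water, O
Why: Acid hydrolysis of the cyclic formimidate (water adds at C2, the C–N bond breaks to the formate ester ammonium salt) followed on neutralisation by O→N formyl transfer; the C5–O bond is never broken, so the new carbinol keeps its configuration, and the acid is used up as the ammonium salt before it can attack the silyl ethers.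

Step 10
Reactants: 13 N-formyl β-hydroxy amino ester
Product: 14 N-formyl amino ester with O1, O3 and O5 silylated
Conditions: TBSOTf, 2,6-lutidine, CH2Cl2, −78 → −20 °C; aq. NaHCO3 work-up
Reagents that add atoms: tert-butyldimethylsilyl triflate, CC(C)(C)[Si](C)(C)OS(=O)(=O)C(F)(F)F
Why: Silyl ether formation on the secondary C1 hydroxyl; any silyl imidate formed on the formamide is hydrolysed in the work-up.

Step 11
Reactants: 14 tris-silylated N-formyl amino ester
Product: 15 N-formyl amino primary alcohol
Conditions: NaBH4, THF/MeOH 4:1, 0 °C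
Reagents that add atoms: none
Why: Chemoselective borohydride reduction, since the methyl ester is activated by the α-formamido and β-silyloxy groups, whereas the myristate is an unactivated ester of a hindered secondary alcohol between two silyloxy groups and should survive at 0 °C.

Step 12
Reactants: 15 N-formyl amino primary alcohol
Product: 16 N-formyl α-amino aldehyde
Conditions: Dess–Martin periodinane, NaHCO3, CH2Cl2, 0 → 25 °C
Reagents that add atoms: none
Why: Dess–Martin oxidation is neutral and buffered, so the aldehyde should form without β-elimination of the C1 silyloxy group; it is used crude at once.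

Step 13
Reactants: 16 N-formyl α-amino aldehyde
Product: 18 2-H ring A oxazole, via 5-bromo-4,5-dihydrooxazole 17 (not isolated)
Conditions: PPh3, (CBrCl2)2, 2,6-di-tert-butyl-4-methylpyridine, CH2Cl2, 0 °C; then DBU, MeCN, 0 → 25 °C
Reagents that add atoms: none
Why: Robinson–Gabriel-type cyclodehydration under phosphonium bromide activation, in which the formamide oxygen closes onto the aldehyde carbon (O1–C5 of ring A) to give the 5-bromo-oxazoline and DBU then removes HBr to aromatise; only a weak hindered base is present while the aldehyde exists, which should suppress silanol elimination, and the ring A C4 stereocentre is erased as planned.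

Step 14
Reactants: 18 2-H ring A oxazole; 19 5-(chloromethyl)oxazole
Product: 21 tris-silylated bis-oxazole, via oxazol-2-ylzinc chloride 20 (not isolated)
Conditions: TMPZnCl·LiCl (1.3 equiv), THF, 25 °C; then 19, Pd(PPh3)4 (5 mol%), THF, 50 °C
Reagents that add atoms: none
Why: Directed zincation at C2, the most acidic C–H of ring A, gives a zinc species that does not ring-open and tolerates the ester; Negishi coupling then follows (oxidative addition of zerovalent palladium into the heterobenzylic C–Cl bond, transmetalation, reductive elimination), and because the amide base is consumed before 19 is added, the C2–H of ring B should stay untouched.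

Step 15
Reactants: 21 tris-silylated bis-oxazole
Product: 22 CNP0268144.1 (target)
Conditions: HF·pyridine, pyridine, THF, 0 → 25 °C
Reagents that add atoms: none
Why: Fluoride desilylation of the three TBS ethers under buffered, weakly acidic conditions, chosen so that the O4 myristate is not driven to O3 or O5 as a basic fluoride source could do.

**Compound list**

1 | 3,4-di-O-acetyl-L-fucal (3,4-di-O-acetyl-1,5-anhydro-2,6-dideoxy-L-lyxo-hex-1-enitol) | C[C@H]1[C@@H](OC(C)=O)[C@@H](OC(C)=O)C=CO1 | starting material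
2 | L-fucal | C[C@H]1[C@@H](O)[C@@H](O)C=CO1 | intermediate
3 | 3-O-(tert-butyldimethylsilyl)-L-fucal | C[C@H]1[C@@H](O)[C@@H](O[Si](C)(C)C(C)(C)C)C=CO1 | intermediate
4 | myristic acid (tetradecanoic acid) | CCCCCCCCCCCCCC(=O)O | starting material
5 | 3-O-(tert-butyldimethylsilyl)-4-O-tetradecanoyl-L-fucal | C[C@H]1[C@@H](OC(=O)CCCCCCCCCCCCC)[C@@H](O[Si](C)(C)C(C)(C)C)C=CO1 | intermediate
6 | 3-O-(tert-butyldimethylsilyl)-4-O-tetradecanoyl-2,6-dideoxy-L-lyxo-hexopyranose (anomer mixture) | C[C@H]1[C@@H](OC(=O)CCCCCCCCCCCCC)[C@@H](O[Si](C)(C)C(C)(C)C)CC(O)O1 | intermediate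
7 | (2S,3R,4S)-2-(tert-butyldimethylsilyloxy)-1-(1,3-dithian-2-yl)-4-hydroxypentan-3-yl tetradecanoate | C[C@H](O)[C@@H](OC(=O)CCCCCCCCCCCCC)[C@@H](O[Si](C)(C)C(C)(C)C)CC1SCCCS1 | intermediate
8 | (2S,3R,4S)-2,4-bis(tert-butyldimethylsilyloxy)-1-(1,3-dithian-2-yl)pentan-3-yl tetradecanoate | C[C@H](O[Si](C)(C)C(C)(C)C)[C@@H](OC(=O)CCCCCCCCCCCCC)[C@@H](O[Si](C)(C)C(C)(C)C)CC1SCCCS1 | intermediate
9 | (3S,4R,5S)-3,5-bis(tert-butyldimethylsilyloxy)-4-(tetradecanoyloxy)hexanal | C[C@H](O[Si](C)(C)C(C)(C)C)[C@@H](OC(=O)CCCCCCCCCCCCC)[C@@H](O[Si](C)(C)C(C)(C)C)CC=O | intermediate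
10 | methyl isocyanoacetate | [C-]#[N+]CC(=O)OC | starting material
11 | methyl (4S,5R)-5-[(2S,3R,4S)-2,4-bis(tert-butyldimethylsilyloxy)-3-(tetradecanoyloxy)pentyl]-4,5-dihydrooxazole-4-carboxylate (trans) | C[C@H](O[Si](C)(C)C(C)(C)C)[C@@H](OC(=O)CCCCCCCCCCCCC)[C@@H](O[Si](C)(C)C(C)(C)C)C[C@@H](O1)[C@H](N=C1)C(=O)OC | intermediate
12 | methyl (2S,3R,5S,6R,7S)-2-amino-5,7-bis(tert-butyldimethylsilyloxy)-3-(formyloxy)-6-(tetradecanoyloxy)octanoate hydrochloride | C[C@H](O[Si](C)(C)C(C)(C)C)[C@@H](OC(=O)CCCCCCCCCCCCC)[C@@H](O[Si](C)(C)C(C)(C)C)C[C@@H](OC=O)[C@H]([NH3+])C(=O)OC.[Cl-] | intermediate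
13 | methyl (2S,3R,5S,6R,7S)-5,7-bis(tert-butyldimethylsilyloxy)-2-formamido-3-hydroxy-6-(tetradecanoyloxy)octanoate | C[C@H](O[Si](C)(C)C(C)(C)C)[C@@H](OC(=O)CCCCCCCCCCCCC)[C@@H](O[Si](C)(C)C(C)(C)C)C[C@@H](O)[C@H](NC=O)C(=O)OC | intermediate
14 | methyl (2S,3R,5S,6R,7S)-3,5,7-tris(tert-butyldimethylsilyloxy)-2-formamido-6-(tetradecanoyloxy)octanoate | C[C@H](O[Si](C)(C)C(C)(C)C)[C@@H](OC(=O)CCCCCCCCCCCCC)[C@@H](O[Si](C)(C)C(C)(C)C)C[C@@H](O[Si](C)(C)C(C)(C)C)[C@H](NC=O)C(=O)OC | intermediate
15 | (2S,3R,4S,6R,7R)-2,4,6-tris(tert-butyldimethylsilyloxy)-7-formamido-8-hydroxyoctan-3-yl tetradecanoate | C[C@H](O[Si](C)(C)C(C)(C)C)[C@@H](OC(=O)CCCCCCCCCCCCC)[C@@H](O[Si](C)(C)C(C)(C)C)C[C@@H](O[Si](C)(C)C(C)(C)C)[C@H](NC=O)CO | intermediate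
16 | (2S,3R,4S,6R,7S)-2,4,6-tris(tert-butyldimethylsilyloxy)-7-formamido-8-oxooctan-3-yl tetradecanoate | C[C@H](O[Si](C)(C)C(C)(C)C)[C@@H](OC(=O)CCCCCCCCCCCCC)[C@@H](O[Si](C)(C)C(C)(C)C)C[C@@H](O[Si](C)(C)C(C)(C)C)[C@H](NC=O)C=O | intermediate
17 | (2S,3R,4S,6R)-6-[(4S)-5-bromo-4,5-dihydrooxazol-4-yl]-2,4,6-tris(tert-butyldimethylsilyloxy)hexan-3-yl tetradecanoate (C5 epimers of the ring) | C[C@H](O[Si](C)(C)C(C)(C)C)[C@@H](OC(=O)CCCCCCCCCCCCC)[C@@H](O[Si](C)(C)C(C)(C)C)C[C@@H](O[Si](C)(C)C(C)(C)C)[C@H](N=CO1)C1Br | intermediate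
18 | (2S,3R,4S,6R)-2,4,6-tris(tert-butyldimethylsilyloxy)-6-(oxazol-4-yl)hexan-3-yl tetradecanoate | C[C@H](O[Si](C)(C)C(C)(C)C)[C@@H](OC(=O)CCCCCCCCCCCCC)[C@@H](O[Si](C)(C)C(C)(C)C)C[C@@H](O[Si](C)(C)C(C)(C)C)c1cocn1 | intermediate
19 | 5-(chloromethyl)oxazole | ClCc1cnco1 | starting material
20 | C2-chlorozincio derivative of 18 (oxazol-2-ylzinc chloride, LiCl complex) | C[C@H](O[Si](C)(C)C(C)(C)C)[C@@H](OC(=O)CCCCCCCCCCCCC)[C@@H](O[Si](C)(C)C(C)(C)C)C[C@@H](O[Si](C)(C)C(C)(C)C)c1coc([Zn]Cl)n1 | intermediate
21 | (2S,3R,4S,6R)-2,4,6-tris(tert-butyldimethylsilyloxy)-6-[2-(oxazol-5-ylmethyl)oxazol-4-yl]hexan-3-yl tetradecanoate | C[C@H](O[Si](C)(C)C(C)(C)C)[C@@H](OC(=O)CCCCCCCCCCCCC)[C@@H](O[Si](C)(C)C(C)(C)C)C[C@@H](O[Si](C)(C)C(C)(C)C)c1coc(Cc2cnco2)n1 | intermediate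
22 | (2S,3R,4S,6R)-2,4,6-trihydroxy-6-[2-(oxazol-5-ylmethyl)oxazol-4-yl]hexan-3-yl tetradecanoate (CNP0268144.1) | CCCCCCCCCCCCCC(=O)O[C@H]([C@H](C)O)[C@@H](O)C[C@@H](O)c1coc(Cc2cnco2)n1 | target

**Step count**

Total: 15 steps. Longest linear sequence: 15 steps (1 → 22); 4, 10 and 19 are bought and enter directly.

**Steps most likely to fail**

Step 8. The catalyst may discriminate poorly between the two aldehyde faces of this α-unbranched, β-silyloxy aldehyde, or the substrate may oppose the ligand, so that much material ends with the wrong configuration at chain C1. Fallback: the fallback sets out from 9 and 10 and corrects the centre by inversion instead of relying on the catalyst alone. The unwanted methyl (4R,5S)-trans-oxazoline-4-carboxylate F1 is separated from 11 and hydrolysed as in step 9 to the (2R,3S)-N-formyl β-hydroxy amino ester F2. DAST in CH2Cl2 at −78 °C then activates the hydroxyl, and the formamide oxygen displaces it with inversion to give the cis-(4R,5R)-oxazoline F3. Catalytic DBU in CH2Cl2 epimerises the ester-bearing C4 to the more stable trans isomer, which is 11, where the material rejoins the route.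

Step 13. The phosphonium bromide may consume the formamide without closing the ring (dehydration towards the isocyanide), brominate the aldehyde, or allow enolisation with loss of silanol from C1. Fallback: the fallback sets out from 16 and closes ring A through the other oxygen. POCl3 and Et3N in CH2Cl2 at −40 °C dehydrate the formamide completely to the α-isocyano aldehyde F4, (2S,3R,4S,6R,7S)-2,4,6-tris(tert-butyldimethylsilyloxy)-7-isocyano-8-oxooctan-3-yl tetradecanoate. On warming with excess Et3N its enolate oxygen adds to the isocyanide carbon (Schöllkopf-type closure, forming O1–C2) and tautomerises to 18, where the route resumes.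

Step 14. Zincation at C2 may be slow or incomplete on the 4-alkyl oxazole, the heterobenzylic chloride may homocouple or self-alkylate at nitrogen, and transmetalation from the electron-poor oxazolylzinc may lag behind these processes. Fallback: the fallback sets out from 18 and 19 and reverses the polarity of the coupling. The zinc species 20 is quenched with I2 to give the 2-iodo ring A oxazole F5. Separately, 19 is converted with Zn dust and LiCl in THF into (oxazol-5-ylmethyl)zinc chloride F6. Pd(PPh3)4-catalysed Negishi coupling of F5 with F6 in THF at 25–50 °C gives 21, where the route resumes.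

**Further compounds**

F1 | step 8 | methyl (4R,5S)-5-[(2S,3R,4S)-2,4-bis(tert-butyldimethylsilyloxy)-3-(tetradecanoyloxy)pentyl]-4,5-dihydrooxazole-4-carboxylate (trans, C5 epimer series) | C[C@H](O[Si](C)(C)C(C)(C)C)[C@@H](OC(=O)CCCCCCCCCCCCC)[C@@H](O[Si](C)(C)C(C)(C)C)C[C@H](O1)[C@@H](N=C1)C(=O)OC
F2 | step 8 | methyl (2R,3S,5S,6R,7S)-5,7-bis(tert-butyldimethylsilyloxy)-2-formamido-3-hydroxy-6-(tetradecanoyloxy)octanoate | C[C@H](O[Si](C)(C)C(C)(C)C)[C@@H](OC(=O)CCCCCCCCCCCCC)[C@@H](O[Si](C)(C)C(C)(C)C)C[C@H](O)[C@@H](NC=O)C(=O)OC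
F3 | step 8 | methyl (4R,5R)-5-[(2S,3R,4S)-2,4-bis(tert-butyldimethylsilyloxy)-3-(tetradecanoyloxy)pentyl]-4,5-dihydrooxazole-4-carboxylate (cis) | C[C@H](O[Si](C)(C)C(C)(C)C)[C@@H](OC(=O)CCCCCCCCCCCCC)[C@@H](O[Si](C)(C)C(C)(C)C)C[C@@H](O1)[C@@H](N=C1)C(=O)OC
F4 | step 13 | (2S,3R,4S,6R,7S)-2,4,6-tris(tert-butyldimethylsilyloxy)-7-isocyano-8-oxooctan-3-yl tetradecanoate | C[C@H](O[Si](C)(C)C(C)(C)C)[C@@H](OC(=O)CCCCCCCCCCCCC)[C@@H](O[Si](C)(C)C(C)(C)C)C[C@@H](O[Si](C)(C)C(C)(C)C)[C@H]([N+]#[C-])C=O
F5 | step 14 | (2S,3R,4S,6R)-2,4,6-tris(tert-butyldimethylsilyloxy)-6-(2-iodooxazol-4-yl)hexan-3-yl tetradecanoate | C[C@H](O[Si](C)(C)C(C)(C)C)[C@@H](OC(=O)CCCCCCCCCCCCC)[C@@H](O[Si](C)(C)C(C)(C)C)C[C@@H](O[Si](C)(C)C(C)(C)C)c1coc(I)n1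
F6 | step 14 | (oxazol-5-ylmethyl)zinc chloride | Cl[Zn]Cc1cnco1
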